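Skeleton numbering used throughout: O1, C2 (carries ring B), C3 (carries C9H2OH), ring A = C3a, C4, C5, C6, C7, C7a.

## Analysis of the target

4-O-Methylbalanophonin is a 2-aryl-2,3-dihydrobenzofuran neolignan. Ring A (C3a to C7a) is fused to the dihydrofuran O1–C2–C3; C2 carries ring B (3,4-dimethoxyphenyl), C3 carries the hydroxymethyl carbon C9, C7 a methoxy group and C5 an (E)-propenal chain. The only stereocentres are the neighbours C2 (R) and C3 (S), with ring B and C9H2OH trans on the five-membered ring. C2 is a benzylic ether next to an electron-rich arene, so acid can ionise O1–C2 and scramble C2. The enal is open to reduction, conjugate addition and base, and the primary alcohol must not interfere with its installation. The difficulty is to set both centres in the absolute sense with no resident stereocentre or directing group nearby, and to bring in the enal late. The strategy rests on C3: it is bonded to C3a of ring A, to C2 and to C9, so it can be delivered as a ring A carbene to the C2=C9 double bond of a styrene. This gives a cyclopropane whose C2–C9 bond is absent from the target and is later cleaved by O1.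

## Retrosynthetic reasoning

**Enal.** The bond between C5 and the propenal chain is cut first, giving bromo alcohol 13 and acetal 14, with acetal 15 as the masked enal that is hydrolysed in the work-up. This keeps the most fragile group out of every earlier step. The bromine of 13 also fills the position para to O1 during the electrophilic ring opening. The forward reaction is a Heck coupling that must give the E alkene at the aldehyde oxidation level without touching C2 or C3.

**C9–O.** The C9–O bond of 13 is traced back to a C9–mercury bond in 10 (through 11 and 12). No skeleton is gained, but the exchange marks C9 as the carbon where an electrophile has entered. The forward reaction is an oxidative demercuration at a primary carbon that leaves C3 alone.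

**O1–C2 cut, C2–C9 reconnected.** In 10 (formed through 9) the O1–C2 bond is cut and C2 is joined to C9, which gives cyclopropyl phenol 8. O1–C2 is the one ring bond that an internal nucleophile can form with a defined stereochemical course while C3 stays a spectator. The gain is that the two centres of a benzylic ether become the two centres of a trans-1,2-diarylcyclopropane, for which a catalytic asymmetric construction exists. In the forward direction the electrophile must land on the CH2 carbon C9 and O1 must displace it at C2 from the rear. The (1S,2S)-trans cyclopropane then gives the (2R,3R)-trans ring.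

**Phenol protection.** Phenol 8 is masked as the methoxymethyl ether 7. The cyclopropanation runs in basic methanol, where a phenoxide next to the carbene carbon would interfere, and an ortho-alkoxy group on the carbene aryl is the pattern this catalysis handles best.

**Cyclopropane.** Cyclopropane 7 is cut at C3–C9 and C2–C3, which leads to tosylhydrazone 4 (carbene precursor, through diazo compound 6) and styrene 5. C3 is the only carbon joined to ring A, C2 and C9, so this cut turns a one-carbon unit and a bought two-carbon unit into both stereocentres at once. The forward step must control trans against cis and the absolute sense.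

**Carbene precursor.** Hydrazone 4 comes from aldehyde 2 and hydrazide 3, and 2 is the protected form of aldehyde 1, which already holds every substituent of ring A in the right place.

## Alternatives that were turned down

**Alternative 1:** Ring A is built last by a vinylketene benzannulation, cutting C4–C5, C6–C7 and C7–C7a.
- Key step: irradiation of 2-diazo-1-[(4S,5R)-4-[(tert-butyldimethylsilyloxy)methyl]-5-(3,4-dimethoxyphenyl)-4,5-dihydrofuran-3-yl]ethan-1-one A2 with tert-butyldimethyl(prop-2-yn-1-yloxy)silane A3. Wolff rearrangement gives a vinylketene, [2+2] addition to the alkyne gives a cyclobutenone, and warming opens it (four electrons) and recloses it (six electrons) to (2R,3S)-3,5-bis[(tert-butyldimethylsilyloxy)methyl]-2-(3,4-dimethoxyphenyl)-2,3-dihydro-1-benzofuran-7-ol A1.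
- For: the mechanism fixes the pattern of ring A (the ketene carbon becomes C7–OH, the alkyne substituent ends at C5). No halogen placeholder, mercury or late palladium step is needed.
- Against: both stereocentres must already be in A2, so the stereochemical problem is only moved into a longer synthesis of an acid-sensitive cyclic enol ether with a benzylic C–O bond. After the annulation the two primary silyl ethers of A1 must be told apart, and O-methylation, desilylation, benzylic oxidation and a two-carbon olefination still follow.
- Comparison: A1 is stronger on the regiochemical security of ring A. The chosen route instead buys the ring A pattern with 1 and creates both stereocentres in one catalytic step, in seven steps overall against well over ten.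

**Alternative 2:** An asymmetric Prins addition interrupted by the phenol, cutting C3–C9 and O1–C2.
- Key step: a confined chiral imidodiphosphorimidate Brønsted acid activates formaldehyde A6; C3 of (E)-4-bromo-2-[2-(3,4-dimethoxyphenyl)ethenyl]-6-methoxyphenol A5 attacks it and O1 captures the C2 cation, giving [(2R,3S)-5-bromo-2-(3,4-dimethoxyphenyl)-7-methoxy-2,3-dihydro-1-benzofuran-3-yl]methanol A4, which is identical with 13.
- For: this is the shortest plan. A5 is about two steps from 1 and A4 needs only the final coupling, so the target would be reached in about four steps without a stoichiometric heavy metal. On step economy it beats the chosen route.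
- Against: the key step lies far outside what such acids have been shown to do. Both alkene carbons carry donor aryl groups (para-methoxy on ring B for a cation at C2, ortho-hydroxy on ring A for a cation at C3), so the direction of attack on A6 is not secured. The free phenol and the veratrole ring can themselves be hydroxymethylated. A long-lived para-methoxybenzylic cation at C2 loosens the ion pair that must transmit chirality, and a 1,2-diarylalkene is a bulky guest for a confined pocket.
- Comparison: the chosen strategy is longer, but its stereo-defining step stays inside a demonstrated substrate class. Its one unprecedented element is a ring opening whose regiochemistry is enforced by ring size and which preserves stereochemistry.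

**Alternative 3:** Ring A from a lactone ketene acetal and a pyrone, cutting C3a–C4 and C7–C7a.
- Key step: the silyl ketene acetal of (4S,5R)-4-[(tert-butyldimethylsilyloxy)methyl]-5-(3,4-dimethoxyphenyl)oxolan-2-one A9 adds across C3 and C6 of methyl 3-bromo-2-oxo-2H-pyran-5-carboxylate A8 (Diels–Alder). Decarboxylative cycloreversion and loss of the silyloxy group aromatise the adduct to methyl (2R,3S)-7-bromo-3-[(tert-butyldimethylsilyloxy)methyl]-2-(3,4-dimethoxyphenyl)-2,3-dihydro-1-benzofuran-5-carboxylate A7.
- For: polarity matching of the electron-poor pyrone and the electron-rich ketene acetal fixes the orientation, and aromatisation drives the step. A trans-disubstituted butyrolactone such as A9 is a classical object of asymmetric synthesis.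
- Against: the stereocentres again need a separate multi-step sequence, and the ketene acetal of a lactone is moisture-sensitive. A7 carries bromine where the C7 methoxy group belongs and an ester where the enal belongs, so a metal-catalysed methoxylation, reduction, oxidation, two-carbon olefination and desilylation follow the key step.
- Comparison: A7 is stronger in relying on robust pericyclic chemistry and on lactone stereocontrol. The chosen strategy keeps all three oxygens of ring A from the starting arene and needs about half the steps.

Key step: step 3

Assumption: the sense of induction of the chiral cobalt catalyst is assigned by analogy with its behaviour towards styrenes; if the (1R,2R) cyclopropane should prevail, the enantiomeric ligand is used.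

## Route

Step 1
Reactants: 1 5-bromo-2-hydroxy-3-methoxybenzaldehyde
Product: 2 5-bromo-3-methoxy-2-(methoxymethoxy)benzaldehyde
Conditions: MOMCl, iPr2NEt, CH2Cl2, 0 °C to rt
Reagents that add atoms: chloromethyl methyl ether (MOMCl), COCCl
Why: O-alkylation of the acidic salicylaldehyde phenol (Williamson-type); the MOM ether should survive carbonate in methanol in step 3, provides the ortho-alkoxy group the cyclopropanation prefers, and leaves with mild acid.

Step 2
Reactants: 2 5-bromo-3-methoxy-2-(methoxymethoxy)benzaldehyde; 3 4-methylbenzenesulfonohydrazide
Product: 4 (E)-N'-[5-bromo-3-methoxy-2-(methoxymethoxy)benzylidene]-4-methylbenzenesulfonohydrazide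
Conditions: MeOH, rt, no acid
Reagents that add atoms: none
Why: Hydrazone condensation of an aromatic aldehyde, which should proceed without added acid so that the MOM acetal is kept; the E hydrazone is expected and should crystallise.

Step 3
Reactants: 4 (E)-N'-[5-bromo-3-methoxy-2-(methoxymethoxy)benzylidene]-4-methylbenzenesulfonohydrazide; 5 3,4-dimethoxystyrene
Product: 7 5-bromo-1-[(1S,2S)-2-(3,4-dimethoxyphenyl)cyclopropyl]-3-methoxy-2-(methoxymethoxy)benzene, via aryldiazomethane 6 (not isolated)
Conditions: Co(Por*) (2 mol%; Por* = D2-symmetric chiral amidoporphyrin dianion, divalent cobalt), Cs2CO3 (2 equiv), 5 (1.5 equiv), MeOH, 40 °C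
Reagents that add atoms: none
Why: Cs2CO3 deprotonates 4 and the anion loses sulfinate (Bamford–Stevens fragmentation), releasing diazo compound 6 slowly; Co(Por*), a complex of divalent cobalt with one unpaired electron, takes up 6 with loss of N2 and becomes a benzylic carbon radical bound to trivalent cobalt. This radical adds to the terminal carbon C9 of styrene 5 (bond C3–C9), and the new benzylic radical at C2 attacks the cobalt-bound carbon C3 in a 3-exo-tet homolytic substitution that forms C2–C3, closes the cyclopropane and returns divalent cobalt. The closest known reaction type is the cobalt-porphyrin metalloradical cyclopropanation of styrenes with aryldiazomethanes generated in the flask from ortho-alkoxybenzaldehyde tosylhydrazones. The trans relation should follow from the ring-closing conformer in which ring B turns away from ring A and from the porphyrin plane. The absolute configuration (1S,2S) is set by the chiral amide pocket of Por*, which decides the face of the cobalt-bound radical that meets the alkene; the ortho-alkoxy oxygen can accept a hydrogen bond from an amide N–H and so fix the orientation of the aryl group. The step needs cyclopropanation to outrun carbene dimerisation to azine or stilbene, which the slow release of 6, the excess of electron-rich 5 and the radical character of the intermediate should secure. The aryl bromide and the MOM ether are inert to carbonate in methanol and to the cobalt radical.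

Step 4
Reactants: 7 5-bromo-1-[(1S,2S)-2-(3,4-dimethoxyphenyl)cyclopropyl]-3-methoxy-2-(methoxymethoxy)benzene
Product: 8 4-bromo-2-[(1S,2S)-2-(3,4-dimethoxyphenyl)cyclopropyl]-6-methoxyphenol
Conditions: HCl (1 M in MeOH), rt to 40 °C
Reagents that add atoms: none
Why: Acid-catalysed methanolysis of the MOM acetal; dilute acid in a nucleophilic solvent should not protonate the arylcyclopropane, so both stereocentres, the aryl bromide and the methyl ethers are kept.

Step 5
Reactants: 8 4-bromo-2-[(1S,2S)-2-(3,4-dimethoxyphenyl)cyclopropyl]-6-methoxyphenol
Product: 10 {[(2R,3R)-5-bromo-2-(3,4-dimethoxyphenyl)-7-methoxy-2,3-dihydro-1-benzofuran-3-yl]methyl}mercury chloride, via organomercury trifluoroacetate 9 (not isolated)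
Conditions: Hg(OCOCF3)2 (1.05 equiv), CH2Cl2, −20 to 0 °C; then sat. aq NaCl
Reagents that add atoms: mercury bis(trifluoroacetate), O=C(O[Hg]OC(=O)C(F)(F)F)C(F)(F)F; sodium chloride, [Na+].[Cl-]
Why: Proposed new method: Hg(OCOCF3)2, an electrophile of divalent mercury, should attack the unsubstituted carbon C9 of the cyclopropane, and the C2–C9 bond then breaks because C2 carries the cation-stabilising 3,4-dimethoxyphenyl ring and because only C2 lies within reach of O1 (attack at C3 would need a four-membered ring); O1 enters at the rear of the breaking C2–C9 bond in a 5-exo-tet closure with inversion at C2 while C3 is a spectator, so the (1S,2S)-trans cyclopropane maps onto the (2R)-trans dihydrobenzofuran (the C3 label changes to R only because C9 now bears mercury), and even a more cation-like opening should close trans because the C3 substituent steers ring B to the opposite face; the closest known reaction type is the stereospecific 1,3-oxymercuration of arylcyclopropanes with inversion at the carbon that takes the oxygen nucleophile, known with water, alcohols and tethered hydroxyl or carboxyl groups but not with an ortho phenol on one of the aryl rings.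

Step 6
Reactants: 10 {[(2R,3R)-5-bromo-2-(3,4-dimethoxyphenyl)-7-methoxy-2,3-dihydro-1-benzofuran-3-yl]methyl}mercury chloride
Product: 13 [(2R,3S)-5-bromo-2-(3,4-dimethoxyphenyl)-7-methoxy-2,3-dihydro-1-benzofuran-3-yl]methanol, via alkylmercury hydride 11 (not isolated), via hydroperoxide 12 (not isolated)
Conditions: NaBH4, O2 (bubbled, 1 atm), DMF, 0 °C to rt
Reagents that add atoms: dioxygen, O=O
Why: Oxidative demercuration: NaBH4 converts 10 into hydride 11, which loses mercury to give the primary C9 radical; O2 at saturation should trap it faster than hydrogen transfer or rearrangement, and NaBH4 reduces hydroperoxide 12 to the alcohol. The radical sits on C9 only, so C2 and C3 are not touched (the C3 label returns to S), and the aryl bromide is inert.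

Step 7
Reactants: 13 [(2R,3S)-5-bromo-2-(3,4-dimethoxyphenyl)-7-methoxy-2,3-dihydro-1-benzofuran-3-yl]methanol; 14 3,3-diethoxyprop-1-ene (acrolein diethyl acetal)
Product: 16 (E)-3-[(2R,3S)-2-(3,4-dimethoxyphenyl)-3-(hydroxymethyl)-7-methoxy-2,3-dihydro-1-benzofuran-5-yl]prop-2-enal (4-O-methylbalanophonin), via diethyl acetal 15 (not isolated)
Conditions: Pd(OAc)2 (3 mol%), nBu4NOAc, K2CO3, KCl, DMF, 90 °C; then 2 M aq HCl, rt
Reagents that add atoms: water, O
Why: Mizoroki–Heck reaction: zerovalent palladium formed in the flask inserts into C5–Br, syn-carbopalladation of 14 at its terminal carbon and syn β-hydride elimination towards the benzylic side should give the E alkene 15; the acetate, carbonate and chloride medium disfavours elimination towards the acetal carbon, which would end as an ester. Dilute acid then hydrolyses the acetal to the enal at room temperature, conditions the primary alcohol and the C2 benzylic ether should tolerate.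

## Compound list

1 | 5-bromo-2-hydroxy-3-methoxybenzaldehyde | COc1cc(Br)cc(C=O)c1O | starting material
2 | 5-bromo-3-methoxy-2-(methoxymethoxy)benzaldehyde | COCOc1c(OC)cc(Br)cc1C=O | intermediate
3 | 4-methylbenzenesulfonohydrazide | Cc1ccc(cc1)S(=O)(=O)NN | starting material
4 | (E)-N'-[5-bromo-3-methoxy-2-(methoxymethoxy)benzylidene]-4-methylbenzenesulfonohydrazide | COCOc1c(OC)cc(Br)cc1/C=N/NS(=O)(=O)c2ccc(C)cc2 | intermediate
5 | 3,4-dimethoxystyrene (4-ethenyl-1,2-dimethoxybenzene) | C=Cc1ccc(OC)c(OC)c1 | starting material
6 | 5-bromo-1-(diazomethyl)-3-methoxy-2-(methoxymethoxy)benzene | COCOc1c(OC)cc(Br)cc1C=[N+]=[N-] | intermediate (not isolated)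
7 | 5-bromo-1-[(1S,2S)-2-(3,4-dimethoxyphenyl)cyclopropyl]-3-methoxy-2-(methoxymethoxy)benzene | COc1ccc([C@H]2C[C@@H]2c3cc(Br)cc(OC)c3OCOC)cc1OC | intermediate
8 | 4-bromo-2-[(1S,2S)-2-(3,4-dimethoxyphenyl)cyclopropyl]-6-methoxyphenol | COc1ccc([C@H]2C[C@@H]2c3cc(Br)cc(OC)c3O)cc1OC | intermediate
9 | {[(2R,3R)-5-bromo-2-(3,4-dimethoxyphenyl)-7-methoxy-2,3-dihydro-1-benzofuran-3-yl]methyl}mercury trifluoroacetate | COc1ccc([C@@H]2Oc3c(OC)cc(Br)cc3[C@H]2C[Hg]OC(=O)C(F)(F)F)cc1OC | intermediate (not isolated)
10 | {[(2R,3R)-5-bromo-2-(3,4-dimethoxyphenyl)-7-methoxy-2,3-dihydro-1-benzofuran-3-yl]methyl}mercury chloride | COc1ccc([C@@H]2Oc3c(OC)cc(Br)cc3[C@H]2C[Hg]Cl)cc1OC | intermediate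
11 | {[(2R,3R)-5-bromo-2-(3,4-dimethoxyphenyl)-7-methoxy-2,3-dihydro-1-benzofuran-3-yl]methyl}mercury hydride | COc1ccc([C@@H]2Oc3c(OC)cc(Br)cc3[C@H]2C[HgH])cc1OC | intermediate (not isolated)
12 | (2R,3S)-5-bromo-2-(3,4-dimethoxyphenyl)-3-(hydroperoxymethyl)-7-methoxy-2,3-dihydro-1-benzofuran | COc1ccc([C@@H]2Oc3c(OC)cc(Br)cc3[C@H]2COO)cc1OC | intermediate (not isolated)
13 | [(2R,3S)-5-bromo-2-(3,4-dimethoxyphenyl)-7-methoxy-2,3-dihydro-1-benzofuran-3-yl]methanol | COc1ccc([C@@H]2Oc3c(OC)cc(Br)cc3[C@H]2CO)cc1OC | intermediate
14 | 3,3-diethoxyprop-1-ene (acrolein diethyl acetal) | C=CC(OCC)OCC | starting material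
15 | [(2R,3S)-5-[(E)-3,3-diethoxyprop-1-en-1-yl]-2-(3,4-dimethoxyphenyl)-7-methoxy-2,3-dihydro-1-benzofuran-3-yl]methanol | COc1ccc([C@@H]2Oc3c(OC)cc(/C=C/C(OCC)OCC)cc3[C@H]2CO)cc1OC | intermediate (not isolated)
16 | (E)-3-[(2R,3S)-2-(3,4-dimethoxyphenyl)-3-(hydroxymethyl)-7-methoxy-2,3-dihydro-1-benzofuran-5-yl]prop-2-enal (4-O-methylbalanophonin) | COc1ccc([C@@H]2Oc3c(OC)cc(/C=C/C=O)cc3[C@H]2CO)cc1OC | target

## Step count and least certain steps

Total step count: 7. Longest linear sequence: 7 steps (1 to 16).

**Step 5 (the one step that carries the label "Proposed new method:").**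
- Most likely failure: competing electrophilic mercuration of ring B (the position para to a methoxy group) before the cyclopropane is attacked, or opening of the C3–C9 bond instead of C2–C9 with capture by trifluoroacetate.
- Ring A is less exposed. Every position ortho or para to O1 is substituted; C4 and C6 are activated only by the C7 methoxy group and flanked by bromine.
- Fallback with known chemistry, from 7 back to 13: 7 is treated with the milder Hg(OAc)2 in THF/H2O. Water opens the cyclopropane at C2 with inversion and gives {(2R,3R)-2-[5-bromo-3-methoxy-2-(methoxymethoxy)phenyl]-3-(3,4-dimethoxyphenyl)-3-hydroxypropyl}mercury acetate F1. Oxidative demercuration as in step 6 (NaBH4, O2, DMF) gives (1R,2S)-2-[5-bromo-3-methoxy-2-(methoxymethoxy)phenyl]-1-(3,4-dimethoxyphenyl)propane-1,3-diol F2. Dilute HCl in THF/MeOH then removes the MOM group and ionises the benzylic alcohol; the phenol captures the cation to close the thermodynamically favoured trans ring under control of the untouched C3, which returns the route to 13.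

**Step 3 (key step).**
- Most likely failure: erosion of enantio- and trans-selectivity, because the 2-methoxymethoxy-3-methoxy pattern is bulkier than a simple ortho-methoxy aryl group and may sit differently in the chiral pocket. Carbene dimerisation is the second concern if the hindered radical adds slowly.
- Fallback, from 2 back to 7: 2 undergoes Horner–Wadsworth–Emmons olefination with diethyl (3,4-dimethoxybenzyl)phosphonate (NaH, THF) to give (E)-5-bromo-1-[2-(3,4-dimethoxyphenyl)ethenyl]-3-methoxy-2-(methoxymethoxy)benzene F3. Stereospecific Simmons–Smith cyclopropanation (Et2Zn, CH2I2, CF3CO2H, CH2Cl2, 0 °C) gives racemic trans-5-bromo-1-[2-(3,4-dimethoxyphenyl)cyclopropyl]-3-methoxy-2-(methoxymethoxy)benzene F4. Preparative chromatography on a chiral stationary phase then delivers 7. The bond construction changes to methylene transfer onto a stilbene, and the absolute configuration comes from separation, at the cost of half the material.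

**Step 6.**
- Most likely failure: hydrogen transfer to the C9 radical before oxygen capture, which gives the reduced C3-methyl by-product, a common leak in borohydride–oxygen demercurations.
- Fallback, from 10 back to 13, avoiding the free radical: iododemercuration with I2 in CH2Cl2 gives (2R,3R)-5-bromo-2-(3,4-dimethoxyphenyl)-3-(iodomethyl)-7-methoxy-2,3-dihydro-1-benzofuran F5. SN2 displacement with CsOAc in DMF gives [(2R,3S)-5-bromo-2-(3,4-dimethoxyphenyl)-7-methoxy-2,3-dihydro-1-benzofuran-3-yl]methyl acetate F6, and K2CO3 in MeOH releases 13.

**Step 7.**
- Most likely failure: slow oxidative addition into the electron-rich C5–Br bond (para to O1) with catalyst decomposition, and β-hydride elimination towards the acetal carbon, which after hydrolysis gives a saturated ester instead of the enal.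
- Fallback, from 13 back to 15: Suzuki–Miyaura coupling of 13 with commercial (E)-2-(3,3-diethoxyprop-1-enyl)-4,4,5,5-tetramethyl-1,3,2-dioxaborolane (Pd(OAc)2, SPhos, K3PO4, dioxane/H2O, 80 °C) forms the same C5–C bond by transmetalation, so the direction of β-hydride elimination no longer matters. Acetal 15 is then hydrolysed as in step 7; no new compound arises.

## Further compounds

F1 | step 5 | {(2R,3R)-2-[5-bromo-3-methoxy-2-(methoxymethoxy)phenyl]-3-(3,4-dimethoxyphenyl)-3-hydroxypropyl}mercury acetate | COc1ccc([C@H](O)[C@H](C[Hg]OC(C)=O)c2cc(Br)cc(OC)c2OCOC)cc1OC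
F2 | step 5 | (1R,2S)-2-[5-bromo-3-methoxy-2-(methoxymethoxy)phenyl]-1-(3,4-dimethoxyphenyl)propane-1,3-diol | COc1ccc([C@H](O)[C@H](CO)c2cc(Br)cc(OC)c2OCOC)cc1OC
F3 | step 3 | (E)-5-bromo-1-[2-(3,4-dimethoxyphenyl)ethenyl]-3-methoxy-2-(methoxymethoxy)benzene | COCOc1c(OC)cc(Br)cc1/C=C/c2ccc(OC)c(OC)c2
F4 | step 3 | racemic trans-5-bromo-1-[2-(3,4-dimethoxyphenyl)cyclopropyl]-3-methoxy-2-(methoxymethoxy)benzene (1:1 mixture of the two enantiomers) | COc1ccc([C@H]2C[C@@H]2c3cc(Br)cc(OC)c3OCOC)cc1OC.COc1ccc([C@@H]2C[C@H]2c3cc(Br)cc(OC)c3OCOC)cc1OC
F5 | step 6 | (2R,3R)-5-bromo-2-(3,4-dimethoxyphenyl)-3-(iodomethyl)-7-methoxy-2,3-dihydro-1-benzofuran | COc1ccc([C@@H]2Oc3c(OC)cc(Br)cc3[C@H]2CI)cc1OC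
F6 | step 6 | [(2R,3S)-5-bromo-2-(3,4-dimethoxyphenyl)-7-methoxy-2,3-dihydro-1-benzofuran-3-yl]methyl acetate | COc1ccc([C@@H]2Oc3c(OC)cc(Br)cc3[C@H]2COC(C)=O)cc1OC
F0 | step 7 | none | none
A1 | alternative 1 | (2R,3S)-3,5-bis[(tert-butyldimethylsilyloxy)methyl]-2-(3,4-dimethoxyphenyl)-2,3-dihydro-1-benzofuran-7-ol | COc1ccc([C@@H]2Oc3c(O)cc(CO[Si](C)(C)C(C)(C)C)cc3[C@H]2CO[Si](C)(C)C(C)(C)C)cc1OC
A2 | alternative 1 | 2-diazo-1-[(4S,5R)-4-[(tert-butyldimethylsilyloxy)methyl]-5-(3,4-dimethoxyphenyl)-4,5-dihydrofuran-3-yl]ethan-1-one | COc1ccc([C@@H]2OC=C(C(=O)C=[N+]=[N-])[C@H]2CO[Si](C)(C)C(C)(C)C)cc1OC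
A3 | alternative 1 | tert-butyldimethyl(prop-2-yn-1-yloxy)silane | C#CCO[Si](C)(C)C(C)(C)C
A4 | alternative 2 | [(2R,3S)-5-bromo-2-(3,4-dimethoxyphenyl)-7-methoxy-2,3-dihydro-1-benzofuran-3-yl]methanol | COc1ccc([C@@H]2Oc3c(OC)cc(Br)cc3[C@H]2CO)cc1OC
A5 | alternative 2 | (E)-4-bromo-2-[2-(3,4-dimethoxyphenyl)ethenyl]-6-methoxyphenol | COc1ccc(/C=C/c2cc(Br)cc(OC)c2O)cc1OC
A6 | alternative 2 | formaldehyde | C=O
A7 | alternative 3 | methyl (2R,3S)-7-bromo-3-[(tert-butyldimethylsilyloxy)methyl]-2-(3,4-dimethoxyphenyl)-2,3-dihydro-1-benzofuran-5-carboxylate | COc1ccc([C@@H]2Oc3c(Br)cc(C(=O)OC)cc3[C@H]2CO[Si](C)(C)C(C)(C)C)cc1OC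
A8 | alternative 3 | methyl 3-bromo-2-oxo-2H-pyran-5-carboxylate | COC(=O)C1=COC(=O)C(Br)=C1
A9 | alternative 3 | (4S,5R)-4-[(tert-butyldimethylsilyloxy)methyl]-5-(3,4-dimethoxyphenyl)oxolan-2-one | COc1ccc([C@@H]2OC(=O)C[C@H]2CO[Si](C)(C)C(C)(C)C)cc1OC
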